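**Strategy.** The route rests on opening ring A (C1, C10–C14) at C1–C10, which leads back to a δ-lactone. An Ireland–Claisen ring contraction of the lactone silyl ketene acetal forms C1–C10 and breaks C12–O in one operation: it closes ring A, creates the quaternary C1 (C15 methyl, C2, C14) and the adjacent C10 stereocentre, and places the ring olefin at C11=C12, the later epoxide site. The precursor is a 4,6-trans 6-alkenyl-4-silyloxy-3-methyl δ-lactone whose Z olefin carries C9 as a PMB-protected hydroxymethyl group. Ring C (γ-lactone) is then built on C9, and ring B (ten-membered, C1–C10) is closed last at C4–C5.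

Key step: step 9

Remark: briarane atom numbers are used throughout. C9 is carried as a PMB ether (a benzyl ether could not be removed later beside the ring olefin and the alkynylsilane). The C3 centre of lactone 13 (C1 of the target) is erased on enolisation in step 9.

Step 1
Reactants: 1 2-[(4-methoxyphenyl)methoxy]acetaldehyde; 2 ethyl 2-[bis(2,2,2-trifluoroethoxy)phosphoryl]propanoate
Product: 3 ethyl (2Z)-4-[(4-methoxyphenyl)methoxy]-2-methylbut-2-enoate
Conditions: KN(SiMe3)2, 18-crown-6, THF, -78 °C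
Reagents that add atoms: none
Why: Still–Gennari olefination; the electron-poor phosphonate with a free potassium counter-ion eliminates from the kinetic adduct and should give the Z enoate (ester cis to CH2OPMB), which fixes the C10=C11 geometry needed in step 9.

Step 2
Reactants: 3 ethyl (2Z)-4-[(4-methoxyphenyl)methoxy]-2-methylbut-2-enoate
Product: 4 (2Z)-4-[(4-methoxyphenyl)methoxy]-2-methylbut-2-en-1-ol
Conditions: iBu2AlH, CH2Cl2, -78 °C
Reagents that add atoms: none
Why: 1,2-reduction of the conjugated ester by the aluminium hydride, which leaves the olefin geometry untouched.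

Step 3
Reactants: 4 (2Z)-4-[(4-methoxyphenyl)methoxy]-2-methylbut-2-en-1-ol
Product: 5 (2Z)-4-[(4-methoxyphenyl)methoxy]-2-methylbut-2-enal
Conditions: MnO2, CH2Cl2, 20 °C
Reagents that add atoms: none
Why: allylic oxidation on MnO2 under neutral conditions, chosen to avoid Z to E isomerisation; the enal is used at once.

Step 4
Reactants: 5 (2Z)-4-[(4-methoxyphenyl)methoxy]-2-methylbut-2-enal; 6 1-methoxy-1,3-bis(trimethylsilyloxy)buta-1,3-diene (Chan's diene)
Product: 8 methyl (5R,6Z)-5-hydroxy-8-[(4-methoxyphenyl)methoxy]-6-methyl-3-oxooct-6-enoate, via bis-silyl adduct 7 (not isolated)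
Conditions: Ti(OiPr)4 (10 mol%), (R)-BINOL (10 mol%), 4 Å MS, THF, -78 to 20 °C; then CF3CO2H (cat.), THF/H2O, 0 °C
Reagents that add atoms: none
Why: catalytic asymmetric vinylogous Mukaiyama aldol; the (R)-BINOL–titanium complex is chosen to expose the Re face of the aldehyde, which sets the C12 carbinol as R (the antipodal ligand would give the enantiomeric series).

Step 5
Reactants: 8 methyl (5R,6Z)-5-hydroxy-8-[(4-methoxyphenyl)methoxy]-6-methyl-3-oxooct-6-enoate
Product: 9 methyl (3S,5R,6Z)-3,5-dihydroxy-8-[(4-methoxyphenyl)methoxy]-6-methyloct-6-enoate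
Conditions: Et2BOMe, NaBH4, THF/MeOH (4:1), -78 °C; then AcOH, MeOH (evaporation)
Reagents that add atoms: none
Why: Narasaka–Prasad reduction; external hydride adds to the six-membered boron chelate and gives the 1,3-syn diol (C14 S), the only diol that lactonises to the 4,6-trans lactone needed for step 9 (an anti-selective reduction would give the cis lactone and the wrong C14).

Step 6
Reactants: 9 methyl (3S,5R,6Z)-3,5-dihydroxy-8-[(4-methoxyphenyl)methoxy]-6-methyloct-6-enoate
Product: 10 (4S,6R)-4-hydroxy-6-{(2Z)-4-[(4-methoxyphenyl)methoxy]but-2-en-2-yl}oxan-2-one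
Conditions: PPTS (cat.), toluene, 60 °C
Reagents that add atoms: none
Why: acid-catalysed lactonisation (intramolecular transesterification, 6-exo-trig) of the δ-hydroxy ester; the syn diol places the C14 hydroxyl trans to the C12 alkenyl group.

Step 7
Reactants: 10 (4S,6R)-4-hydroxy-6-{(2Z)-4-[(4-methoxyphenyl)methoxy]but-2-en-2-yl}oxan-2-one
Product: 11 (4S,6R)-4-{[tert-butyl(dimethyl)silyl]oxy}-6-{(2Z)-4-[(4-methoxyphenyl)methoxy]but-2-en-2-yl}oxan-2-one
Conditions: TBSCl, imidazole, DMF, 20 °C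
Reagents that add atoms: tert-butyl(chloro)dimethylsilane, CC(C)(C)[Si](C)(C)Cl
Why: imidazole-catalysed silylation of the secondary alcohol; the TBS ether at C14 is meant to survive every step up to step 25.

Step 8
Reactants: 11 (4S,6R)-4-{[tert-butyl(dimethyl)silyl]oxy}-6-{(2Z)-4-[(4-methoxyphenyl)methoxy]but-2-en-2-yl}oxan-2-one
Product: 13 (3R,4S,6R)-4-{[tert-butyl(dimethyl)silyl]oxy}-6-{(2Z)-4-[(4-methoxyphenyl)methoxy]but-2-en-2-yl}-3-methyloxan-2-one, via lithium enolate 12 (not isolated)
Conditions: LiN(iPr)2, THF, -78 °C; MeI, -78 to -40 °C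
Reagents that add atoms: iodomethane, CI
Why: lactone enolate alkylation, expected anti to the neighbouring silyloxy group; the low temperature is chosen to suppress β-elimination, and the new centre is erased in step 9.

Step 9
Reactants: 13 (3R,4S,6R)-4-{[tert-butyl(dimethyl)silyl]oxy}-6-{(2Z)-4-[(4-methoxyphenyl)methoxy]but-2-en-2-yl}-3-methyloxan-2-one
Product: 16 (1R,2S,6S)-6-{[tert-butyl(dimethyl)silyl]oxy}-2-{[(4-methoxyphenyl)methoxy]methyl}-1,3-dimethylcyclohex-3-ene-1-carboxylic acid, via silyl ketene acetal 14 (not isolated), via trimethylsilyl ester 15 (not isolated)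
Conditions: LiN(SiMe3)2, TMSCl/Et3N (premixed), THF, -78 to 20 °C; toluene, 110 °C; then 1 M HCl, THF, 0 °C
Reagents that add atoms: none
Why: Enolisation with in situ silylation gives the cyclic silyl ketene acetal 14, which undergoes a concerted suprafacial [3,3]-sigmatropic shift (Ireland–Claisen rearrangement of an alkenyl lactone, a known ring contraction) in which C1–C10 forms while C12–O breaks. Ring A is closed by this C1–C10 bond through a boat-shaped six-centre array, the only one the lactone tether allows (a bicyclo[2.2.2]octane-like transition state), so the cyclohexene arises by ring contraction and not by an ionic cyclisation. C1 is controlled by the C12 carbinol centre: bonding can only occur on the lactone face that carries the alkenyl group, which places the C2 carboxyl cis to the C14 silyloxy group and the C15 methyl trans to it. C10 is controlled by the olefin geometry: in the boat array the Z-disposed C9 points away from the O–C2 bridge and ends trans to C2, so the Z purity from step 1 is the selectivity that must be secured. The trans lactone keeps the C14 silyloxy group on the convex face, away from the alkenyl bridge, and immediate trapping of the enolate as 14 is meant to forestall β-elimination of the silyloxide.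

Step 10
Reactants: 16 (1R,2S,6S)-6-{[tert-butyl(dimethyl)silyl]oxy}-2-{[(4-methoxyphenyl)methoxy]methyl}-1,3-dimethylcyclohex-3-ene-1-carboxylic acid; 17 ethynyltrimethylsilane
Product: 19 1-[(1R,2S,6S)-6-{[tert-butyl(dimethyl)silyl]oxy}-2-{[(4-methoxyphenyl)methoxy]methyl}-1,3-dimethylcyclohex-3-en-1-yl]-3-(trimethylsilyl)prop-2-yn-1-one, via acid chloride 18 (not isolated)
Conditions: 1-chloro-N,N,2-trimethylprop-1-en-1-amine, CH2Cl2, 0 °C; then 17, PdCl2(PPh3)2 (2 mol%), CuI (4 mol%), Et3N, THF, 20 °C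
Reagents that add atoms: none
Why: acyl Sonogashira coupling; the neutral chloro-enamine converts the hindered acid into its chloride without acid, and the acylpalladium/copper acetylide coupling gives the ynone that brings in C3 and C4.

Step 11
Reactants: 19 the TMS-ynone
Product: 20 (2S)-propargylic alcohol (19 with C2=O reduced to C2–OH)
Conditions: RuCl[(S,S)-TsDPEN](p-cymene) (3 mol%), i-PrOH, 20 °C
Reagents that add atoms: none
Why: Noyori asymmetric transfer hydrogenation of an alkynyl ketone; with the (S,S) catalyst the alkyne acts as the π-directing group and hydride should be delivered so that C2 becomes S (catalyst control over the α-quaternary substrate).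

Step 12
Reactants: 20 (2S)-propargylic alcohol
Product: 21 C2 triethylsilyl ether of 20
Conditions: TESOTf, 2,6-lutidine, CH2Cl2, -78 to 0 °C
Reagents that add atoms: triethylsilyl trifluoromethanesulfonate, CC[Si](CC)(CC)OS(=O)(=O)C(F)(F)F
Why: silyl triflate silylation of the hindered carbinol; TES is chosen at C2 so that it can later be removed beside the C14 TBS ether.

Step 13
Reactants: 21 C2 triethylsilyl ether
Product: 22 iodoalkyne (21 with C≡C–SiMe3 changed to C≡C–I)
Conditions: N-iodosuccinimide, AgNO3 (10 mol%), acetone, 20 °C, dark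
Reagents that add atoms: N-iodosuccinimide, O=C1CCC(=O)N1I
Why: silver-catalysed iododesilylation of the alkynylsilane through the silver acetylide.

Step 14
Reactants: 22 iodoalkyne
Product: 23 (3Z)-iodoalkene (C3=C4 cis, iodine on C4)
Conditions: 2-nitrobenzenesulfonylhydrazide, Et3N, THF/i-PrOH (1:1), 20 °C
Reagents that add atoms: none
Why: diimide reduction; diimide formed in situ transfers two hydrogens syn to the iodoalkyne and should give the Z iodoalkene, while the trisubstituted ring olefin reacts far more slowly.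

Step 15
Reactants: 23 (3Z)-iodoalkene
Product: 24 C9 primary alcohol (23 without the PMB group)
Conditions: DDQ, CH2Cl2/pH 7 buffer (10:1), 0 °C
Reagents that add atoms: none
Why: oxidative PMB ether cleavage (hydride abstraction by DDQ, hydrolysis of the oxocarbenium ion); silyl ethers, iodoalkene and ring olefin should be untouched.

Step 16
Reactants: 24 C9 primary alcohol
Product: 25 C9 aldehyde
Conditions: Dess–Martin periodinane, NaHCO3, CH2Cl2, 0 °C
Reagents that add atoms: none
Why: Dess–Martin oxidation under buffered conditions, chosen so that the β,γ-unsaturated aldehyde is neither epimerised at C10 nor conjugated; it is used crude.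

Step 17
Reactants: 26 diethyl (2S)-2-hydroxybutanedioate (diethyl L-malate)
Product: 28 diethyl (2S,3R)-2-hydroxy-3-methylbutanedioate, via dilithio alkoxide enolate 27 (not isolated)
Conditions: LiN(iPr)2 (2.1 equiv), THF, -78 to -20 °C; MeI, -78 °C
Reagents that add atoms: iodomethane, CI
Why: Fráter–Seebach alkylation; the chelated alkoxide enolate is methylated anti to the alkoxide, which sets C17 (R) next to the C8 carbinol.

Step 18
Reactants: 28 diethyl (2S,3R)-2-hydroxy-3-methylbutanedioate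
Product: 29 (2S,3R)-2-hydroxy-3-methylbutanedioic acid
Conditions: KOH, H2O/EtOH, 0 to 20 °C; then HCl (aq)
Reagents that add atoms: water (delivered as hydroxide), O
Why: saponification of both esters; cold hydroxide should not epimerise C17 because the alkoxide carboxylate resists enolisation.

Step 19
Reactants: 29 (2S,3R)-2-hydroxy-3-methylbutanedioic acid; 30 2,2-dimethylpropanal
Product: 31 (2R)-2-[(2S,4S)-2-tert-butyl-5-oxo-1,3-dioxolan-4-yl]propanoic acid
Conditions: TsOH (cat.), H2SO4 (cat.), pentane, reflux, Dean–Stark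
Reagents that add atoms: none
Why: acetalisation of the α-hydroxy acid; the five-membered dioxolanone is preferred over the six-membered acetal of the β-hydroxy acid, and the cis isomer (tert-butyl cis to the side chain) should predominate and be purified by crystallisation.

Step 20
Reactants: 31 (2R)-2-[(2S,4S)-2-tert-butyl-5-oxo-1,3-dioxolan-4-yl]propanoic acid; 25 C9 aldehyde
Product: 35 aldol adduct acid (C8–C9 bond formed; C9–OTES; dioxolanone intact; C19 carboxylic acid), via dilithium enolate 32 (not isolated), via dilithium aldolate 33 (not isolated), via bis-triethylsilyl derivative 34 (not isolated)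
Conditions: LiN(SiMe3)2 (2.1 equiv), THF, -78 °C; 25, -78 °C; TESOTf, -78 to -40 °C; then pH 7 buffer
Reagents that add atoms: triethylsilyl trifluoromethanesulfonate, CC[Si](CC)(CC)OS(=O)(=O)C(F)(F)F
Why: aldol addition of a dioxolanone enolate (self-regeneration of the stereocentre): the aldehyde approaches trans to the tert-butyl group, which regenerates C8 with retention, and the enolate (side chain cis to OLi) reacts through a Zimmerman–Traxler chair that puts C9–O anti to C8–O, which is also the Felkin–Anh face of 25 (attack anti to the quaternary C1), so C9 should be R; silylation of the aldolate in the flask blocks retro-aldol and lactonisation onto C19.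

Step 21
Reactants: 35 aldol adduct acid; 36 1-methoxy-4-[(prop-2-yn-1-yloxy)methyl]benzene
Product: 39 ynone acid (C7 ketone bearing C6≡C5–C16H2OPMB; free tertiary C8–OH; C19 acid), via lithium acetylide 37 (not isolated), via hemiketal adduct 38 (not isolated)
Conditions: 36, n-BuLi, THF, -78 °C; BF3·OEt2; 35, -78 °C; then NH4Cl (aq)
Reagents that add atoms: none
Why: addition of a boron trifluoride-activated lithium acetylide to the acetal-type lactone carbonyl; the tetrahedral adduct should persist at -78 °C and collapse on work-up to the ynone, with loss of 2,2-dimethylpropanal and release of the C8 hydroxyl.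

Step 22
Reactants: 39 ynone acid
Product: 41 lactone (ring C closed; C7 S, C8 S, C17 R; C8–OH free), via hydroxy acid 40 (not isolated)
Conditions: Zn(BH4)2, Et2O, -30 °C; then PPTS (cat.), CH2Cl2, 20 °C
Reagents that add atoms: none
Why: chelation-controlled 1,2-reduction: zinc bridges the ketone and the C8 hydroxyl and hydride should enter from the side of the smaller C17 branch (anti to the C9 branch), giving C7 S; the γ-hydroxy acid then closes ring C by 5-exo-trig lactonisation onto C19.

Step 23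
Reactants: 41 lactone
Product: 42 C2,C9-diol (both TES ethers removed; C14–OTBS kept)
Conditions: HF·pyridine, pyridine, THF, 0 °C
Reagents that add atoms: none
Why: fluoride-mediated desilylation; triethylsilyl ethers are far more labile than the hindered TBS ether at C14, so only C2–OH and C9–OH should be released.

Step 24
Reactants: 42 C2,C9-diol
Product: 43 C2,C9-diacetate
Conditions: Ac2O, pyridine, DMAP (cat.), CH2Cl2, 20 °C
Reagents that add atoms: acetic anhydride, CC(=O)OC(C)=O
Why: DMAP-catalysed acylation of the two secondary hydroxyls; the tertiary C8 hydroxyl is too hindered to react, and prompt acetylation of C9–OH prevents lactone migration.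

Step 25
Reactants: 43 C2,C9-diacetate
Product: 44 C14 alcohol
Conditions: HF (48% aq.), MeCN, 20 °C
Reagents that add atoms: none
Why: acidic fluoride cleavage of the hindered TBS ether before any epoxide is present; acetates, lactone and PMB ether are stable to these conditions.

Step 26
Reactants: 44 C14 alcohol
Product: 45 (11S,12R)-epoxide
Conditions: VO(acac)2 (5 mol%), t-BuOOH, CH2Cl2, 20 °C
Reagents that add atoms: tert-butyl hydroperoxide, CC(C)(C)OO
Why: hydroxyl-directed epoxidation: the axial homoallylic C14 hydroxyl binds vanadium and delivers oxygen to the face of C11=C12 syn to itself, which is also the face anti to the axial C15 methyl; iodoalkene and alkyne are inert.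

Step 27
Reactants: 45 (11S,12R)-epoxide
Product: 46 C2,C9,C14-triacetate
Conditions: Ac2O, pyridine, DMAP (cat.), CH2Cl2, 20 °C
Reagents that add atoms: acetic anhydride, CC(=O)OC(C)=O
Why: DMAP-catalysed acylation of the C14 hydroxyl; the tertiary C8 hydroxyl again stays free.

Step 28
Reactants: 46 C2,C9,C14-triacetate
Product: 47 C16 propargylic alcohol
Conditions: DDQ, CH2Cl2/pH 7 buffer (10:1), 0 °C
Reagents that add atoms: none
Why: oxidative cleavage of the propargylic PMB ether; epoxide, acetates and lactone tolerate buffered DDQ.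

Step 29
Reactants: 47 C16 propargylic alcohol
Product: 48 alkenylstannane (SnBu3 on C5, cis to C7; C16–OH free)
Conditions: [Cp*RuCl]4 (2.5 mol%), Bu3SnH, CH2Cl2, 20 °C
Reagents that add atoms: tributyltin hydride, CCCC[SnH](CCCC)CCCC
Why: hydroxyl-directed ruthenium-catalysed trans-hydrostannation: the propargylic C16 hydroxyl hydrogen-bonds to the chloride on ruthenium, tin goes to C5 (next to the carbinol) and hydrogen to C6 on the opposite side, so tin ends cis to C7.

Step 30
Reactants: 48 alkenylstannane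
Product: 49 CNP0296793.1 (target)
Conditions: Pd(PPh3)4 (10 mol%), copper thiophene-2-carboxylate Cu(O2CC4H3S), [Ph2PO2][NBu4], DMF, 20 °C, 1 mM
Reagents that add atoms: none
Why: intramolecular Stille coupling: oxidative addition of zerovalent palladium to the Z iodoalkene, copper-assisted transmetalation of the hindered stannane and reductive elimination form C4–C5 with retention at both olefins and close ring B on a substrate preorganised by the two trans arms on ring A; no stereocentre is formed.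

**Compound list**

1 | 2-[(4-methoxyphenyl)methoxy]acetaldehyde | O=CCOCc1ccc(OC)cc1 | starting material
2 | ethyl 2-[bis(2,2,2-trifluoroethoxy)phosphoryl]propanoate | CCOC(=O)C(C)P(=O)(OCC(F)(F)F)OCC(F)(F)F | starting material
3 | ethyl (2Z)-4-[(4-methoxyphenyl)methoxy]-2-methylbut-2-enoate | CCOC(=O)/C(C)=C\COCc1ccc(OC)cc1 | intermediate
4 | (2Z)-4-[(4-methoxyphenyl)methoxy]-2-methylbut-2-en-1-ol | OC/C(C)=C\COCc1ccc(OC)cc1 | intermediate
5 | (2Z)-4-[(4-methoxyphenyl)methoxy]-2-methylbut-2-enal | O=C/C(C)=C\COCc1ccc(OC)cc1 | intermediate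
6 | 1-methoxy-1,3-bis(trimethylsilyloxy)buta-1,3-diene | COC(O[Si](C)(C)C)=CC(=C)O[Si](C)(C)C | starting material
7 | methyl (5R,6Z)-8-[(4-methoxyphenyl)methoxy]-6-methyl-3,5-bis(trimethylsilyloxy)octa-2,6-dienoate (bis-silyl adduct) | COC(=O)C=C(O[Si](C)(C)C)C[C@@H](O[Si](C)(C)C)/C(C)=C\COCc1ccc(OC)cc1 | intermediate
8 | methyl (5R,6Z)-5-hydroxy-8-[(4-methoxyphenyl)methoxy]-6-methyl-3-oxooct-6-enoate | COC(=O)CC(=O)C[C@@H](O)/C(C)=C\COCc1ccc(OC)cc1 | intermediate
9 | methyl (3S,5R,6Z)-3,5-dihydroxy-8-[(4-methoxyphenyl)methoxy]-6-methyloct-6-enoate | COC(=O)C[C@@H](O)C[C@@H](O)/C(C)=C\COCc1ccc(OC)cc1 | intermediate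
10 | (4S,6R)-4-hydroxy-6-{(2Z)-4-[(4-methoxyphenyl)methoxy]but-2-en-2-yl}oxan-2-one | O=C1O[C@@H](/C(C)=C\COCc2ccc(OC)cc2)C[C@H](O)C1 | intermediate
11 | (4S,6R)-4-{[tert-butyl(dimethyl)silyl]oxy}-6-{(2Z)-4-[(4-methoxyphenyl)methoxy]but-2-en-2-yl}oxan-2-one | O=C1O[C@@H](/C(C)=C\COCc2ccc(OC)cc2)C[C@H](O[Si](C)(C)C(C)(C)C)C1 | intermediate
12 | lithium enolate of 11 | [Li]OC1=C[C@@H](O[Si](C)(C)C(C)(C)C)C[C@H](/C(C)=C\COCc2ccc(OC)cc2)O1 | intermediate
13 | (3R,4S,6R)-4-{[tert-butyl(dimethyl)silyl]oxy}-6-{(2Z)-4-[(4-methoxyphenyl)methoxy]but-2-en-2-yl}-3-methyloxan-2-one (key-step precursor) | O=C1O[C@@H](/C(C)=C\COCc2ccc(OC)cc2)C[C@H](O[Si](C)(C)C(C)(C)C)[C@H]1C | intermediate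
14 | cyclic trimethylsilyl ketene acetal of 13 | CC1=C(O[Si](C)(C)C)O[C@@H](/C(C)=C\COCc2ccc(OC)cc2)C[C@@H]1O[Si](C)(C)C(C)(C)C | intermediate
15 | trimethylsilyl ester of 16 | C[Si](C)(C)OC(=O)[C@@]1(C)[C@@H](O[Si](C)(C)C(C)(C)C)CC=C(C)[C@@H]1COCc2ccc(OC)cc2 | intermediate
16 | (1R,2S,6S)-6-{[tert-butyl(dimethyl)silyl]oxy}-2-{[(4-methoxyphenyl)methoxy]methyl}-1,3-dimethylcyclohex-3-ene-1-carboxylic acid (key-step product) | OC(=O)[C@@]1(C)[C@@H](O[Si](C)(C)C(C)(C)C)CC=C(C)[C@@H]1COCc2ccc(OC)cc2 | intermediate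
17 | ethynyltrimethylsilane | C#C[Si](C)(C)C | starting material
18 | acid chloride of 16 | ClC(=O)[C@@]1(C)[C@@H](O[Si](C)(C)C(C)(C)C)CC=C(C)[C@@H]1COCc2ccc(OC)cc2 | intermediate
19 | 1-[(1R,2S,6S)-6-{[tert-butyl(dimethyl)silyl]oxy}-2-{[(4-methoxyphenyl)methoxy]methyl}-1,3-dimethylcyclohex-3-en-1-yl]-3-(trimethylsilyl)prop-2-yn-1-one | C[Si](C)(C)C#CC(=O)[C@@]1(C)[C@@H](O[Si](C)(C)C(C)(C)C)CC=C(C)[C@@H]1COCc2ccc(OC)cc2 | intermediate
20 | (2S)-propargylic alcohol from 19 | C[Si](C)(C)C#C[C@@H](O)[C@@]1(C)[C@@H](O[Si](C)(C)C(C)(C)C)CC=C(C)[C@@H]1COCc2ccc(OC)cc2 | intermediate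
21 | C2 triethylsilyl ether of 20 | C[Si](C)(C)C#C[C@@H](O[Si](CC)(CC)CC)[C@@]1(C)[C@@H](O[Si](C)(C)C(C)(C)C)CC=C(C)[C@@H]1COCc2ccc(OC)cc2 | intermediate
22 | iodoalkyne | IC#C[C@@H](O[Si](CC)(CC)CC)[C@@]1(C)[C@@H](O[Si](C)(C)C(C)(C)C)CC=C(C)[C@@H]1COCc2ccc(OC)cc2 | intermediate
23 | (3Z)-iodoalkene | I/C=C\[C@@H](O[Si](CC)(CC)CC)[C@@]1(C)[C@@H](O[Si](C)(C)C(C)(C)C)CC=C(C)[C@@H]1COCc2ccc(OC)cc2 | intermediate
24 | C9 primary alcohol | I/C=C\[C@@H](O[Si](CC)(CC)CC)[C@@]1(C)[C@@H](O[Si](C)(C)C(C)(C)C)CC=C(C)[C@@H]1CO | intermediate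
25 | C9 aldehyde | I/C=C\[C@@H](O[Si](CC)(CC)CC)[C@@]1(C)[C@@H](O[Si](C)(C)C(C)(C)C)CC=C(C)[C@@H]1C=O | intermediate
26 | diethyl (2S)-2-hydroxybutanedioate | CCOC(=O)[C@@H](O)CC(=O)OCC | starting material
27 | dilithio alkoxide enolate of 26 | CCOC(=O)[C@@H](O[Li])C=C(O[Li])OCC | intermediate
28 | diethyl (2S,3R)-2-hydroxy-3-methylbutanedioate | CCOC(=O)[C@@H](O)[C@@H](C)C(=O)OCC | intermediate
29 | (2S,3R)-2-hydroxy-3-methylbutanedioic acid | OC(=O)[C@@H](O)[C@@H](C)C(=O)O | intermediate
30 | 2,2-dimethylpropanal | CC(C)(C)C=O | starting material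
31 | (2R)-2-[(2S,4S)-2-tert-butyl-5-oxo-1,3-dioxolan-4-yl]propanoic acid | O=C1O[C@@H](C(C)(C)C)O[C@H]1[C@@H](C)C(=O)O | intermediate
32 | dilithium enolate carboxylate of 31 | [Li]OC1=C([C@@H](C)C(=O)O[Li])O[C@H](C(C)(C)C)O1 | intermediate
33 | dilithium aldolate from 25 and 32 | I/C=C\[C@@H](O[Si](CC)(CC)CC)[C@@]1(C)[C@@H](O[Si](C)(C)C(C)(C)C)CC=C(C)[C@@H]1[C@@H](O[Li])[C@]2(O[C@H](C(C)(C)C)OC2=O)[C@@H](C)C(=O)O[Li] | intermediate
34 | C9 triethylsilyl ether, triethylsilyl ester of the aldol adduct | I/C=C\[C@@H](O[Si](CC)(CC)CC)[C@@]1(C)[C@@H](O[Si](C)(C)C(C)(C)C)CC=C(C)[C@@H]1[C@@H](O[Si](CC)(CC)CC)[C@]2(O[C@H](C(C)(C)C)OC2=O)[C@@H](C)C(=O)O[Si](CC)(CC)CC | intermediate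
35 | aldol adduct acid (C9–OTES, dioxolanone, C19 acid) | I/C=C\[C@@H](O[Si](CC)(CC)CC)[C@@]1(C)[C@@H](O[Si](C)(C)C(C)(C)C)CC=C(C)[C@@H]1[C@@H](O[Si](CC)(CC)CC)[C@]2(O[C@H](C(C)(C)C)OC2=O)[C@@H](C)C(=O)O | intermediate
36 | 1-methoxy-4-[(prop-2-yn-1-yloxy)methyl]benzene | C#CCOCc1ccc(OC)cc1 | starting material
37 | lithium acetylide of 36 | [Li]C#CCOCc1ccc(OC)cc1 | intermediate
38 | hemiketal adduct of 37 to 35 (drawn protonated, C7 undefined) | I/C=C\[C@@H](O[Si](CC)(CC)CC)[C@@]1(C)[C@@H](O[Si](C)(C)C(C)(C)C)CC=C(C)[C@@H]1[C@@H](O[Si](CC)(CC)CC)[C@]2(O[C@H](C(C)(C)C)OC2(O)C#CCOCc3ccc(OC)cc3)[C@@H](C)C(=O)O | intermediate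
39 | ynone acid | I/C=C\[C@@H](O[Si](CC)(CC)CC)[C@@]1(C)[C@@H](O[Si](C)(C)C(C)(C)C)CC=C(C)[C@@H]1[C@@H](O[Si](CC)(CC)CC)[C@@](O)(C(=O)C#CCOCc2ccc(OC)cc2)[C@@H](C)C(=O)O | intermediate
40 | (7S)-hydroxy acid | I/C=C\[C@@H](O[Si](CC)(CC)CC)[C@@]1(C)[C@@H](O[Si](C)(C)C(C)(C)C)CC=C(C)[C@@H]1[C@@H](O[Si](CC)(CC)CC)[C@@](O)([C@@H](O)C#CCOCc2ccc(OC)cc2)[C@@H](C)C(=O)O | intermediate
41 | lactone (ring C closed) | I/C=C\[C@@H](O[Si](CC)(CC)CC)[C@@]1(C)[C@@H](O[Si](C)(C)C(C)(C)C)CC=C(C)[C@@H]1[C@@H](O[Si](CC)(CC)CC)[C@@]2(O)[C@H](C#CCOCc3ccc(OC)cc3)OC(=O)[C@@H]2C | intermediate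
42 | C2,C9-diol | I/C=C\[C@@H](O)[C@@]1(C)[C@@H](O[Si](C)(C)C(C)(C)C)CC=C(C)[C@@H]1[C@@H](O)[C@@]2(O)[C@H](C#CCOCc3ccc(OC)cc3)OC(=O)[C@@H]2C | intermediate
43 | C2,C9-diacetate | I/C=C\[C@@H](OC(C)=O)[C@@]1(C)[C@@H](O[Si](C)(C)C(C)(C)C)CC=C(C)[C@@H]1[C@@H](OC(C)=O)[C@@]2(O)[C@H](C#CCOCc3ccc(OC)cc3)OC(=O)[C@@H]2C | intermediate
44 | C14 alcohol | I/C=C\[C@@H](OC(C)=O)[C@@]1(C)[C@@H](O)CC=C(C)[C@@H]1[C@@H](OC(C)=O)[C@@]2(O)[C@H](C#CCOCc3ccc(OC)cc3)OC(=O)[C@@H]2C | intermediate
45 | (11S,12R)-epoxide | I/C=C\[C@@H](OC(C)=O)[C@@]1(C)[C@@H](O)C[C@H]2O[C@@]2(C)[C@@H]1[C@@H](OC(C)=O)[C@@]3(O)[C@H](C#CCOCc4ccc(OC)cc4)OC(=O)[C@@H]3C | intermediate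
46 | C2,C9,C14-triacetate | I/C=C\[C@@H](OC(C)=O)[C@@]1(C)[C@@H](OC(C)=O)C[C@H]2O[C@@]2(C)[C@@H]1[C@@H](OC(C)=O)[C@@]3(O)[C@H](C#CCOCc4ccc(OC)cc4)OC(=O)[C@@H]3C | intermediate
47 | C16 propargylic alcohol | I/C=C\[C@@H](OC(C)=O)[C@@]1(C)[C@@H](OC(C)=O)C[C@H]2O[C@@]2(C)[C@@H]1[C@@H](OC(C)=O)[C@@]3(O)[C@H](C#CCO)OC(=O)[C@@H]3C | intermediate
48 | alkenylstannane (Bu3Sn on C5, cis to C7) | I/C=C\[C@@H](OC(C)=O)[C@@]1(C)[C@@H](OC(C)=O)C[C@H]2O[C@@]2(C)[C@@H]1[C@@H](OC(C)=O)[C@@]3(O)[C@H](/C=C(CO)\[Sn](CCCC)(CCCC)CCCC)OC(=O)[C@@H]3C | intermediate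
49 | CNP0296793.1 | CC(=O)O[C@H]1C[C@H]2O[C@@]2(C)[C@@H]2[C@@H](OC(C)=O)[C@@]3(O)[C@H](/C=C(CO)\C=C/[C@@H](OC(C)=O)[C@@]12C)OC(=O)[C@@H]3C | target

**Step count.** Total: 30 steps (27 in the main line, 3 for dioxolanone 31). Longest linear sequence: 27 steps (steps 1–16 and 20–30).

**Steps most likely to fail**

1. Step 30 (closure of ring B). The reductive elimination that forms the strained ten-membered Z,Z-diene may be slow, so that intermolecular coupling or protodestannylation of the hindered stannane takes over. Fallback: the route leaves at 48; iododestannylation (I2, CH2Cl2, 0 °C) gives the bis(alkenyl iodide) F1, and a palladium-free, Ullmann-type reductive cyclisation with excess copper thiophene-2-carboxylate Cu(O2CC4H3S) in NMP at 20 °C under high dilution forms C4–C5 and returns to 49.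

2. Step 20 (aldol that forms C8–C9). The basic lithium enolate may take the C10 proton of the hindered β,γ-unsaturated aldehyde instead of adding (enolisation, epimerisation at C10, olefin migration), or the aldolate may revert before it is silylated. Fallback: the route leaves at 31; radical bromination (NBS, AIBN, PhCF3, 80 °C) gives the 5-bromo dioxolanone acid F2, which after conversion to its lithium carboxylate is coupled with 25 in a Reformatsky reaction mediated by SmI2 (THF, -78 °C). The samarium enolate is far less basic and should add trans to the tert-butyl group as before; TESOTf and buffer then return to 35.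

3. Step 9 (ring contraction). The lactone enolate may lose the β-silyloxide before it is trapped, or the ketene acetal may decompose at 110 °C before the boat transition state is reached. Fallback: the route leaves at 10; dianion methylation (LiN(iPr)2, 2.2 equiv, then MeI) gives the hydroxy lactone F3, whose dilithium alkoxide enolate (LiN(iPr)2, THF, -78 °C to reflux) undergoes the enolate Claisen rearrangement as a dianion, in which the alkoxide cannot leave, to give the hydroxy acid F4. Bis-silylation (TBSOTf, 2,6-lutidine) gives the silyl ether silyl ester F5, and hydrolysis of the silyl ester (K2CO3, MeOH/H2O) returns to 16.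

**Further compounds**

F1 | step 30 | bis(alkenyl iodide): 48 with SnBu3 replaced by I | I/C=C\[C@@H](OC(C)=O)[C@@]1(C)[C@@H](OC(C)=O)C[C@H]2O[C@@]2(C)[C@@H]1[C@@H](OC(C)=O)[C@@]3(O)[C@H](/C=C(CO)\I)OC(=O)[C@@H]3C
F2 | step 20 | (2S)-2-[(2R)-4-bromo-2-tert-butyl-5-oxo-1,3-dioxolan-4-yl]propanoic acid | O=C1O[C@@H](C(C)(C)C)OC1(Br)[C@@H](C)C(=O)O
F3 | step 9 | (3R,4S,6R)-4-hydroxy-6-{(2Z)-4-[(4-methoxyphenyl)methoxy]but-2-en-2-yl}-3-methyloxan-2-one | O=C1O[C@@H](/C(C)=C\COCc2ccc(OC)cc2)C[C@H](O)[C@H]1C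
F4 | step 9 | 6-hydroxy-2-{[(4-methoxyphenyl)methoxy]methyl}-1,3-dimethylcyclohex-3-ene-1-carboxylic acid (stereocentres as in 16) | OC(=O)[C@@]1(C)[C@@H](O)CC=C(C)[C@@H]1COCc2ccc(OC)cc2
F5 | step 9 | tert-butyldimethylsilyl ester of 16 | CC(C)(C)[Si](C)(C)OC(=O)[C@@]1(C)[C@@H](O[Si](C)(C)C(C)(C)C)CC=C(C)[C@@H]1COCc2ccc(OC)cc2
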